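**Plan**

- Enabling feature: ring A carries four adjacent oxygenated carbons, C5–C8, which are the four carbons of dimethyl squarate; the ring-fusion bond C4a=C8a is the enol-ether C5=C6 bond of a monocyclic 2-aryl-4-pyranone (ring C).
- Retrosynthetic cuts, in order: the two O–benzyl bonds and the O–methyl bonds at C5 and C8; C8–C8a (6π closure of ring A); C4a–C5 (pyranonyl–metal plus squarate); C2–C3 and O1–C8a (hetero-Diels–Alder of ring C).
- Forward order: ring B is bought with the aldehyde; ring C is made by cycloaddition, iodinated at the future C4a and dehydrogenated to the pyranone; ring A is grown last from squarate by thermal ring expansion; two methylations and debenzylation finish.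
- Stereochemistry: the target has no stereocentre, axis or stereogenic double bond, so it is a single achiral compound and the single-enantiomer requirement is met by constitution. The centres formed on the way (C2 of the dihydropyranone, the cyclobutenone carbinol, C8a of the dienone) are racemic and are all erased.

Key step: step 5

**Route**

Step 1
Reactants: 1 3,4-bis(benzyloxy)benzaldehyde; 2 Danishefsky's diene, (E)-1-methoxy-3-(trimethylsilyloxy)buta-1,3-diene
Product: 4 2-[3,4-bis(benzyloxy)phenyl]-2,3-dihydro-4H-pyran-4-one (racemic), via cycloadduct 3 (not isolated)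
Conditions: ZnCl2 (20 mol%), THF, rt; then TFA (cat.), CH2Cl2, 0 °C
Reagents that add atoms: none
Why: The Lewis-acid-catalysed hetero-Diels–Alder reaction of an aryl aldehyde with Danishefsky's diene, followed by acid-induced loss of methanol and the silyl group, is the standard entry to 2-aryl-2,3-dihydro-4-pyranones; the C2 centre forms racemic and is removed in step 3.

Step 2
Reactants: 4 2-[3,4-bis(benzyloxy)phenyl]-2,3-dihydro-4H-pyran-4-one
Product: 5 2-[3,4-bis(benzyloxy)phenyl]-5-iodo-2,3-dihydro-4H-pyran-4-one (racemic)
Conditions: I2 (2 equiv), pyridine/CH2Cl2 1:1, 0 °C → rt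
Reagents that add atoms: iodine, II
Why: Pyridine-mediated α-iodination of the vinylogous ester (I2/pyridine enone iodination) can only occur at C5, because C3 is still sp3 at this oxidation level, and the reagent is too mild to iodinate the dialkoxyarene.

Step 3
Reactants: 5 2-[3,4-bis(benzyloxy)phenyl]-5-iodo-2,3-dihydro-4H-pyran-4-one
Product: 8 2-[3,4-bis(benzyloxy)phenyl]-5-iodo-4H-pyran-4-one, via lithium enolate 6 (not isolated), via sulfilimine adduct 7 (not isolated)
Conditions: LDA (1.1 equiv), THF, −78 °C; then PhS(Cl)=NtBu (1.2 equiv), −78 °C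
Reagents that add atoms: none
Why: In a Mukaiyama dehydrogenation, kinetic α′-deprotonation at C3, S-sulfinimidoylation of the enolate and intramolecular syn elimination with the C2–H should install the C2=C3 bond at low temperature, giving the pyranone and erasing the C2 centre.

Step 4
Reactants: 8 2-[3,4-bis(benzyloxy)phenyl]-5-iodo-4H-pyran-4-one; 9 dimethyl squarate (3,4-dimethoxycyclobut-3-ene-1,2-dione)
Product: 11 4-{6-[3,4-bis(benzyloxy)phenyl]-4-oxo-4H-pyran-3-yl}-4-hydroxy-2,3-dimethoxycyclobut-2-en-1-one (racemic), via pyranonylmagnesium chloride 10 (not isolated)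
Conditions: iPrMgCl·LiCl (1.05 equiv), THF, −78 → −60 °C; then cannulated into 9 (1.3 equiv), THF, −78 °C; sat. aq NH4Cl
Reagents that add atoms: none
Why: Iodine–magnesium exchange with the turbo-Grignard reagent is fast on an alkenyl iodide α to a carbonyl and tolerates the weakly electrophilic pyranone, and the alkenylmagnesium should add 1,2 (Grignard addition) to one of the two equivalent carbonyls of the symmetric squarate, so no regiochemical question arises; the carbinol centre is racemic and is destroyed in step 5.

Step 5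
Reactants: 11 4-{6-[3,4-bis(benzyloxy)phenyl]-4-oxo-4H-pyran-3-yl}-4-hydroxy-2,3-dimethoxycyclobut-2-en-1-one
Product: 14 3',4'-bis(benzyloxy)-5,8-dihydroxy-6,7-dimethoxyflavone, via dienylketene 12 (not isolated), via cyclohexadienone 13 (not isolated)
Conditions: degassed p-xylene (0.02 M), 130 °C, Ar
Reagents that add atoms: none
Why: Thermal conrotatory 4π opening of the cyclobutenone cleaves the carbonyl–carbinol bond to give the (Z)-dienylketene 12, whose ketene carbon (future C8) bonds to the oxygen-bound CH of the pyranone (future C8a) to give dienone 13, which enolises to the aromatic 5,8-hydroquinone. The closest known reaction type is the Moore rearrangement of 4-alkenyl- and 4-aryl-4-hydroxycyclobutenones derived from squarate esters into highly oxygenated hydroquinones. The one ring closed is the six-membered carbocyclic A ring, formed by a thermal disrotatory 6π electrocyclisation that makes the C8–C8a bond. No lasting stereocentre results, since the carbinol centre is lost on ring opening and the sp3 C8a of 13 is lost on tautomerisation. The step needs torquoselectivity, secured by the donor hydroxyl rotating outward so that the pyranonyl group turns inward next to the ketene. Regiochemistry is fixed because the only CH flanking the attachment carbon is the O-bound one (the other neighbour is the pyranone carbonyl) and squarate is symmetric, so the four oxygens arrive on C5–C8; degassing should keep the hydroquinone from oxidising to the quinone.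

Step 6
Reactants: 14 3',4'-bis(benzyloxy)-5,8-dihydroxy-6,7-dimethoxyflavone
Product: 15 3',4'-bis(benzyloxy)-5,6,7,8-tetramethoxyflavone
Conditions: Me2SO4 (6 equiv), K2CO3 (8 equiv), acetone, reflux, Ar
Reagents that add atoms: dimethyl sulfate, COS(=O)(=O)OC
Why: Williamson-type O-methylation with excess dimethyl sulfate and carbonate at reflux is the standard way to etherify both the free 8-hydroxyl and the hydrogen-bonded 5-hydroxyl of a flavone, and the benzyl ethers are inert to it.

Step 7
Reactants: 15 3',4'-bis(benzyloxy)-5,6,7,8-tetramethoxyflavone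
Product: 16 3',4'-dihydroxy-5,6,7,8-tetramethoxyflavone (target)
Conditions: H2 (1 atm), 10% Pd/C, EtOAc/MeOH, rt
Reagents that add atoms: none
Why: Catalytic hydrogenolysis of benzyl aryl ethers at atmospheric pressure is expected to be much faster than reduction of the flavone C2=C3 bond and leaves the methyl ethers untouched, so the catechol is released last.

**Compound list**

1 | 3,4-bis(benzyloxy)benzaldehyde | O=Cc1ccc(OCc2ccccc2)c(OCc2ccccc2)c1 | starting material
2 | Danishefsky's diene, (E)-1-methoxy-3-(trimethylsilyloxy)buta-1,3-diene | CO/C=C/C(=C)O[Si](C)(C)C | starting material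
3 | 6-[3,4-bis(benzyloxy)phenyl]-2-methoxy-4-(trimethylsilyloxy)-3,6-dihydro-2H-pyran (cycloadduct, racemic diastereomer mixture, not isolated) | COC1C=C(O[Si](C)(C)C)CC(c2ccc(OCc3ccccc3)c(OCc3ccccc3)c2)O1 | intermediate
4 | 2-[3,4-bis(benzyloxy)phenyl]-2,3-dihydro-4H-pyran-4-one (racemic) | O=C1C=COC(c2ccc(OCc3ccccc3)c(OCc3ccccc3)c2)C1 | intermediate
5 | 2-[3,4-bis(benzyloxy)phenyl]-5-iodo-2,3-dihydro-4H-pyran-4-one (racemic) | O=C1CC(c2ccc(OCc3ccccc3)c(OCc3ccccc3)c2)OC=C1I | intermediate
6 | lithium 2-[3,4-bis(benzyloxy)phenyl]-5-iodo-2H-pyran-4-olate (lithium enolate, racemic, not isolated) | [Li]OC1=CC(c2ccc(OCc3ccccc3)c(OCc3ccccc3)c2)OC=C1I | intermediate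
7 | 2-[3,4-bis(benzyloxy)phenyl]-3-(N-tert-butyl-S-phenylsulfinimidoyl)-5-iodo-2,3-dihydro-4H-pyran-4-one (sulfilimine adduct, not isolated) | O=C1C(S(=NC(C)(C)C)c2ccccc2)C(c2ccc(OCc3ccccc3)c(OCc3ccccc3)c2)OC=C1I | intermediate
8 | 2-[3,4-bis(benzyloxy)phenyl]-5-iodo-4H-pyran-4-one | O=c1cc(-c2ccc(OCc3ccccc3)c(OCc3ccccc3)c2)occ1I | intermediate
9 | dimethyl squarate (3,4-dimethoxycyclobut-3-ene-1,2-dione) | COC1=C(OC)C(=O)C1=O | starting material
10 | {6-[3,4-bis(benzyloxy)phenyl]-4-oxo-4H-pyran-3-yl}magnesium chloride (not isolated) | O=c1cc(-c2ccc(OCc3ccccc3)c(OCc3ccccc3)c2)occ1[Mg]Cl | intermediate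
11 | 4-{6-[3,4-bis(benzyloxy)phenyl]-4-oxo-4H-pyran-3-yl}-4-hydroxy-2,3-dimethoxycyclobut-2-en-1-one (racemic) | COC1=C(OC)C(O)(c2coc(-c3ccc(OCc4ccccc4)c(OCc4ccccc4)c3)cc2=O)C1=O | intermediate
12 | (Z)-4-{6-[3,4-bis(benzyloxy)phenyl]-4-oxo-4H-pyran-3-yl}-4-hydroxy-2,3-dimethoxybuta-1,3-dien-1-one (dienylketene, not isolated) | O=C=C(OC)/C(OC)=C(/O)c1coc(-c2ccc(OCc3ccccc3)c(OCc3ccccc3)c2)cc1=O | intermediate
13 | 2-[3,4-bis(benzyloxy)phenyl]-5-hydroxy-6,7-dimethoxy-4H-chromene-4,8(8aH)-dione (cyclohexadienone, racemic, not isolated) | COC1=C(OC)C(=O)C2OC(c3ccc(OCc4ccccc4)c(OCc4ccccc4)c3)=CC(=O)C2=C1O | intermediate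
14 | 3',4'-bis(benzyloxy)-5,8-dihydroxy-6,7-dimethoxyflavone | COc1c(OC)c(O)c2c(=O)cc(-c3ccc(OCc4ccccc4)c(OCc4ccccc4)c3)oc2c1O | intermediate
15 | 3',4'-bis(benzyloxy)-5,6,7,8-tetramethoxyflavone | COc1c(OC)c(OC)c2c(=O)cc(-c3ccc(OCc4ccccc4)c(OCc4ccccc4)c3)oc2c1OC | intermediate
16 | 3',4'-dihydroxy-5,6,7,8-tetramethoxyflavone | COc1c(OC)c(OC)c2c(=O)cc(-c3ccc(O)c(O)c3)oc2c1OC | target

**Step count and risks**

Total steps: 7. Longest linear sequence: 7 steps (from aldehyde 1).

Steps most likely to fail:

1. Step 4. The magnesiated pyranone may fragment by β-elimination of the ring oxygen (ring opening to an ynone enolate) before it is trapped, or the Grignard species may attack the pyranone C6 or a second squarate carbonyl. The fallback sets out from 8 and avoids a polar carbon–magnesium bond. Direct insertion of zinc dust in the presence of LiCl (THF, 25 °C) should give {6-[3,4-bis(benzyloxy)phenyl]-4-oxo-4H-pyran-3-yl}zinc iodide F1, a covalent organozinc that should not eliminate. MgCl2-promoted 1,2-addition of this reagent to the strained dione 9 and aqueous work-up would return to the route at 11.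

2. Step 5. The ring opening may not be fully outward-selective for the hydroxyl, so that the ketene is captured by the free tertiary hydroxyl (butenolide formation) instead of the pyranone double bond, and the electron-rich hydroquinone may oxidise to the 5,8-quinone during heating or isolation. The fallback sets out from 11 and changes the group on the carbinol oxygen. O-methylation (MeI, Ag2O, K2CO3, MeCN) should give 4-{6-[3,4-bis(benzyloxy)phenyl]-4-oxo-4H-pyran-3-yl}-2,3,4-trimethoxycyclobut-2-en-1-one F2, which has no hydroxyl to trap the ketene. The same thermal ring expansion of the ether (p-xylene, 130 °C) is expected to give 3',4'-bis(benzyloxy)-8-hydroxy-5,6,7-trimethoxyflavone F3, a monophenol that is far less prone to oxidation and already carries the C5 methyl ether. Methylation of its single free 8-hydroxyl (Me2SO4, K2CO3, acetone) returns to the route at 15.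

3. Step 3. The α′-lithium enolate is a 4-oxido-2H-pyran and may open by retro-oxa-Michael (E1cB) or electrocyclic ring opening before sulfinimidoyl transfer, and LDA may attack the iodoalkene. The fallback sets out from 5 and avoids a lithium enolate. Soft enolisation (TMSOTf, Et3N, CH2Cl2, 0 °C) should give 2-[3,4-bis(benzyloxy)phenyl]-5-iodo-4-(trimethylsilyloxy)-2H-pyran F4. Oxidation of this silyl dienol ether with the IBX·4-methoxypyridine N-oxide complex in DMSO at room temperature (hypervalent-iodine dehydrogenation of silyl enol ethers) would return to the route at 8.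

**Further compounds**

F1 | step 4 | {6-[3,4-bis(benzyloxy)phenyl]-4-oxo-4H-pyran-3-yl}zinc iodide | O=c1cc(-c2ccc(OCc3ccccc3)c(OCc3ccccc3)c2)occ1[Zn]I
F2 | step 5 | 4-{6-[3,4-bis(benzyloxy)phenyl]-4-oxo-4H-pyran-3-yl}-2,3,4-trimethoxycyclobut-2-en-1-one (racemic) | COC1=C(OC)C(OC)(c2coc(-c3ccc(OCc4ccccc4)c(OCc4ccccc4)c3)cc2=O)C1=O
F3 | step 5 | 3',4'-bis(benzyloxy)-8-hydroxy-5,6,7-trimethoxyflavone | COc1c(OC)c(OC)c2c(=O)cc(-c3ccc(OCc4ccccc4)c(OCc4ccccc4)c3)oc2c1O
F4 | step 3 | 2-[3,4-bis(benzyloxy)phenyl]-5-iodo-4-(trimethylsilyloxy)-2H-pyran (racemic) | C[Si](C)(C)OC1=CC(c2ccc(OCc3ccccc3)c(OCc3ccccc3)c2)OC=C1I
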